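**Retrosynthetic overview**
- Target ⇒ global O-demethylation of a dodecamethyl ether whose ring C is already a free pyrogallol.
- Ring C (the only ring that is built, and built last) ⇒ [4+2] union of a β-aryloxy enal (C5–C6=C1(O-AB)–C2H2–O-DEF) with diethyl ketomalonate (C3–C4). C4–C5 is made by a carbene-derived acyl-anion (Breslow) addition to the keto group, C2–C3 by Dieckmann closure, and the spare ester leaves as diethyl carbonate on aromatisation.
- Enal ⇒ oxa-Michael addition of the hindered A–B phenol to an ynal; ynal ⇒ D–E–F phenol + propargyl bromide + DMF.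
- A–B and D–E–F phenols ⇒ iterative Ullmann C–O coupling of a phenol with a bromo-dimethoxybenzaldehyde, each followed by Baeyer–Villiger/Dakin conversion of CHO into the next OH. Rings A, B, D, E, F are bought as arenes.

Assumption: the target has no stereocentre and is achiral, so no enantiocontrol is needed; the only stereo-element on the way (the C=C of 18) is erased on aromatisation.

Notation: rings are lettered A to F from the 2,4,6-trihydroxyphenyl end to the 3,4,5-trihydroxyphenyl end. Ring C atoms: C1 (O-ring B), C2 (O-ring D), C3–C5 (OH), C6 (H). AB-O = 2,6-dimethoxy-4-(2,4,6-trimethoxyphenoxy)phenoxy. DEF-O = 4-[3,5-dimethoxy-4-(3,4,5-trimethoxyphenoxy)phenoxy]-3,5-dimethoxyphenoxy.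

**Route**

Step 1
Reactants: 1 3,4,5-trimethoxyphenol; 2 4-bromo-3,5-dimethoxybenzaldehyde
Product: 3 3,5-dimethoxy-4-(3,4,5-trimethoxyphenoxy)benzaldehyde
Conditions: CuI (10 mol %), pyridine-2-carboxylic acid (20 mol %), K3PO4 (2 equiv), DMSO, 90 °C, Ar
Reagents that add atoms: none
Why: Ullmann-type copper-catalysed C–O coupling, in which the para-formyl group activates the C–Br bond between the two methoxy groups and the non-enolisable aldehyde survives K3PO4.

Step 2
Reactants: 3 3,5-dimethoxy-4-(3,4,5-trimethoxyphenoxy)benzaldehyde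
Product: 5 3,5-dimethoxy-4-(3,4,5-trimethoxyphenoxy)phenol, via aryl formate 4 (not isolated)
Conditions: mCPBA (1.3 equiv), CH2Cl2, 0 °C to rt; aq. NaHCO3 wash; then K2CO3 (0.2 equiv), MeOH, rt
Reagents that add atoms: 3-chloroperbenzoic acid (mCPBA), OOC(=O)c1cccc(Cl)c1
Why: Baeyer–Villiger (Dakin-type) oxidation, in which the electron-rich para-aryloxy aryl group migrates in preference to hydride and mild methanolysis of formate 4 frees the phenol without touching the diaryl ether.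

Step 3
Reactants: 5 3,5-dimethoxy-4-(3,4,5-trimethoxyphenoxy)phenol; 2 4-bromo-3,5-dimethoxybenzaldehyde
Product: 6 4-[3,5-dimethoxy-4-(3,4,5-trimethoxyphenoxy)phenoxy]-3,5-dimethoxybenzaldehyde
Conditions: CuI (10 mol %), pyridine-2-carboxylic acid (20 mol %), K3PO4 (2 equiv), DMSO, 90 °C, Ar
Reagents that add atoms: none
Why: second Ullmann-type C–O coupling of an unhindered phenol with the same formyl-activated aryl bromide, which adds ring D.

Step 4
Reactants: 6 4-[3,5-dimethoxy-4-(3,4,5-trimethoxyphenoxy)phenoxy]-3,5-dimethoxybenzaldehyde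
Product: 8 4-[3,5-dimethoxy-4-(3,4,5-trimethoxyphenoxy)phenoxy]-3,5-dimethoxyphenol, via aryl formate 7 (not isolated)
Conditions: mCPBA (1.3 equiv), CH2Cl2, 0 °C to rt; aq. NaHCO3 wash; then K2CO3 (0.2 equiv), MeOH, rt
Reagents that add atoms: 3-chloroperbenzoic acid (mCPBA), OOC(=O)c1cccc(Cl)c1
Why: Baeyer–Villiger (Dakin-type) oxidation as in step 2, giving the unhindered ring D phenol.

Step 5
Reactants: 8 4-[3,5-dimethoxy-4-(3,4,5-trimethoxyphenoxy)phenoxy]-3,5-dimethoxyphenol; 9 propargyl bromide (3-bromoprop-1-yne)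
Product: 10 2-[3,5-dimethoxy-4-(3,4,5-trimethoxyphenoxy)phenoxy]-1,3-dimethoxy-5-(prop-2-yn-1-yloxy)benzene
Conditions: K2CO3 (2 equiv), acetone, 56 °C
Reagents that add atoms: none
Why: Williamson ether synthesis (SN2 of the phenoxide on the propargylic bromide), which makes the future C2–O bond of ring C by alkylation instead of a hindered arylation.

Step 6
Reactants: 10 2-[3,5-dimethoxy-4-(3,4,5-trimethoxyphenoxy)phenoxy]-1,3-dimethoxy-5-(prop-2-yn-1-yloxy)benzene
Product: 12 4-(DEF-O)but-2-ynal, via lithium acetylide 11 (not isolated)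
Conditions: n-BuLi (1.05 equiv), THF, −78 °C; DMF (2 equiv), −78 to 0 °C; inverse quench into cold 10 % aq. KH2PO4
Reagents that add atoms: N,N-dimethylformamide (DMF), CN(C)C=O
Why: selective deprotonation of the terminal alkyne and formylation of the lithium acetylide with DMF (Bouveault-type formylation), with an inverse acidic quench so that the liberated dimethylamine does not add to the ynal.

Step 7
Reactants: 13 2,4,6-trimethoxyphenol; 14 4-bromo-2,6-dimethoxybenzaldehyde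
Product: 15 2,6-dimethoxy-4-(2,4,6-trimethoxyphenoxy)benzaldehyde
Conditions: CuI (10 mol %), pyridine-2-carboxylic acid (20 mol %), K3PO4 (2 equiv), DMSO, 90 °C, Ar
Reagents that add atoms: none
Why: Ullmann-type C–O coupling of a di-ortho-substituted phenol, a case this ligand system handles, with an unhindered para-formyl aryl bromide.

Step 8
Reactants: 15 2,6-dimethoxy-4-(2,4,6-trimethoxyphenoxy)benzaldehyde
Product: 17 2,6-dimethoxy-4-(2,4,6-trimethoxyphenoxy)phenol, via aryl formate 16 (not isolated)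
Conditions: mCPBA (1.1 equiv), CH2Cl2, 0 °C; aq. NaHCO3 wash; then K2CO3 (0.2 equiv), MeOH, rt
Reagents that add atoms: 3-chloroperbenzoic acid (mCPBA), OOC(=O)c1cccc(Cl)c1
Why: Baeyer–Villiger (Dakin-type) oxidation, especially easy for an ortho,ortho,para-trioxygenated benzaldehyde, which unveils the hindered ring B phenol.

Step 9
Reactants: 17 2,6-dimethoxy-4-(2,4,6-trimethoxyphenoxy)phenol; 12 4-(DEF-O)but-2-ynal
Product: 18 (E)-3-(AB-O)-4-(DEF-O)but-2-enal
Conditions: 1,4-diazabicyclo[2.2.2]octane (10 mol %), CH2Cl2, 0 °C to rt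
Reagents that add atoms: none
Why: amine-catalysed oxa-Michael (conjugate) addition of the phenol to the ynal, an atom-economic step that splits nothing off and gives the push–pull enal mainly as the E isomer, whose geometry is irrelevant because it equilibrates through the dienolate in step 10.

Step 10
Reactants: 18 (E)-3-(AB-O)-4-(DEF-O)but-2-enal; 19 diethyl ketomalonate (diethyl 2-oxopropanedioate)
Product: 22 4-(DEF-O)-5-(AB-O)benzene-1,2,3-triol, via α-ketol 20 (not isolated), via cyclic keto ester 21 (not isolated)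
Conditions: 19 (1.1 equiv), 2-(pentafluorophenyl)-6,7-dihydro-5H-pyrrolo[2,1-c][1,2,4]triazol-2-ium tetrafluoroborate (20 mol %), iPr2NEt (20 mol %), 4 Å sieves, THF, rt; then LiN(SiMe3)2 (3.5 equiv), −78 to 0 °C; degassed aq. HCl
Reagents that add atoms: none
Why: Proposed new method: the carbene adds to the aldehyde of 18 and the resulting Breslow intermediate, an acyl-anion equivalent (this β,β-disubstituted β-aryloxy enal is a poor homoenolate donor and a poor benzoin acceptor), attacks the very electrophilic, non-enolisable keto group of 19 to join C5 to C4 in α-ketol 20; LiN(SiMe3)2 then forms the γ-dienolate at C2, which closes ring C by a 6-exo Dieckmann condensation onto either of the two equivalent esters to give 21, and the expelled ethoxide removes the remaining ester as diethyl carbonate because the leaving carbanion is the phenolate of aromatic 22; the closest known reactions are the carbene-catalysed cross-benzoin of aldehydes with α-keto esters, the Claisen-type cyclisation of polyketo esters to phloroglucinols and the retro-Claisen cleavage of 2,2-disubstituted 1,3-diketones, and no stereocentre survives.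

Step 11
Reactants: 22 4-(DEF-O)-5-(AB-O)benzene-1,2,3-triol
Product: 23 CNP0270681.0 (target)
Conditions: BBr3 (30 equiv), CH2Cl2, −78 °C to rt; then H2O, 0 °C; Sephadex LH-20 (MeOH), Ar
Reagents that add atoms: none
Why: Lewis-acid cleavage of the twelve aryl methyl ethers (bromide attacks the O-methyl carbon of each boron-bound ether), while the five diaryl ether bonds carry no sp3 carbon and are untouched.

**Compound list**
1 | 3,4,5-trimethoxyphenol | COc1cc(O)cc(OC)c1OC | starting material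
2 | 4-bromo-3,5-dimethoxybenzaldehyde | COc1cc(C=O)cc(OC)c1Br | starting material
3 | 3,5-dimethoxy-4-(3,4,5-trimethoxyphenoxy)benzaldehyde | COc1cc(C=O)cc(OC)c1Oc1cc(OC)c(OC)c(OC)c1 | intermediate
4 | 3,5-dimethoxy-4-(3,4,5-trimethoxyphenoxy)phenyl formate (not isolated) | COc1cc(OC=O)cc(OC)c1Oc1cc(OC)c(OC)c(OC)c1 | intermediate
5 | 3,5-dimethoxy-4-(3,4,5-trimethoxyphenoxy)phenol | COc1cc(O)cc(OC)c1Oc1cc(OC)c(OC)c(OC)c1 | intermediate
6 | 4-[3,5-dimethoxy-4-(3,4,5-trimethoxyphenoxy)phenoxy]-3,5-dimethoxybenzaldehyde | COc1cc(C=O)cc(OC)c1Oc1cc(OC)c(Oc2cc(OC)c(OC)c(OC)c2)c(OC)c1 | intermediate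
7 | 4-[3,5-dimethoxy-4-(3,4,5-trimethoxyphenoxy)phenoxy]-3,5-dimethoxyphenyl formate (not isolated) | COc1cc(OC=O)cc(OC)c1Oc1cc(OC)c(Oc2cc(OC)c(OC)c(OC)c2)c(OC)c1 | intermediate
8 | 4-[3,5-dimethoxy-4-(3,4,5-trimethoxyphenoxy)phenoxy]-3,5-dimethoxyphenol (rings D–E–F phenol) | COc1cc(O)cc(OC)c1Oc1cc(OC)c(Oc2cc(OC)c(OC)c(OC)c2)c(OC)c1 | intermediate
9 | propargyl bromide (3-bromoprop-1-yne) | BrCC#C | starting material
10 | 2-[3,5-dimethoxy-4-(3,4,5-trimethoxyphenoxy)phenoxy]-1,3-dimethoxy-5-(prop-2-yn-1-yloxy)benzene | C#CCOc1cc(OC)c(Oc2cc(OC)c(Oc3cc(OC)c(OC)c(OC)c3)c(OC)c2)c(OC)c1 | intermediate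
11 | lithium acetylide of 10 (not isolated) | [Li]C#CCOc1cc(OC)c(Oc2cc(OC)c(Oc3cc(OC)c(OC)c(OC)c3)c(OC)c2)c(OC)c1 | intermediate
12 | 4-(DEF-O)but-2-ynal | O=CC#CCOc1cc(OC)c(Oc2cc(OC)c(Oc3cc(OC)c(OC)c(OC)c3)c(OC)c2)c(OC)c1 | intermediate
13 | 2,4,6-trimethoxyphenol | COc1cc(OC)c(O)c(OC)c1 | starting material
14 | 4-bromo-2,6-dimethoxybenzaldehyde | COc1cc(Br)cc(OC)c1C=O | starting material
15 | 2,6-dimethoxy-4-(2,4,6-trimethoxyphenoxy)benzaldehyde | COc1cc(OC)c(Oc2cc(OC)c(C=O)c(OC)c2)c(OC)c1 | intermediate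
16 | 2,6-dimethoxy-4-(2,4,6-trimethoxyphenoxy)phenyl formate (not isolated) | COc1cc(OC)c(Oc2cc(OC)c(OC=O)c(OC)c2)c(OC)c1 | intermediate
17 | 2,6-dimethoxy-4-(2,4,6-trimethoxyphenoxy)phenol (rings A–B phenol) | COc1cc(OC)c(Oc2cc(OC)c(O)c(OC)c2)c(OC)c1 | intermediate
18 | (E)-3-(AB-O)-4-(DEF-O)but-2-enal | O=C/C=C(/Oc1c(OC)cc(Oc2c(OC)cc(OC)cc2OC)cc1OC)COc1cc(OC)c(Oc2cc(OC)c(Oc3cc(OC)c(OC)c(OC)c3)c(OC)c2)c(OC)c1 | intermediate
19 | diethyl ketomalonate (diethyl 2-oxopropanedioate) | CCOC(=O)C(=O)C(=O)OCC | starting material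
20 | diethyl 2-hydroxy-2-[(E)-3-(AB-O)-4-(DEF-O)but-2-enoyl]propanedioate (not isolated) | CCOC(=O)C(O)(C(=O)OCC)C(=O)/C=C(/Oc1c(OC)cc(Oc2c(OC)cc(OC)cc2OC)cc1OC)COc1cc(OC)c(Oc2cc(OC)c(Oc3cc(OC)c(OC)c(OC)c3)c(OC)c2)c(OC)c1 | intermediate
21 | ethyl 1-hydroxy-2,6-dioxo-3-(DEF-O)-4-(AB-O)cyclohex-4-ene-1-carboxylate (transient mixture of diastereomers, not isolated) | CCOC(=O)C1(O)C(=O)C=C(Oc2c(OC)cc(Oc3c(OC)cc(OC)cc3OC)cc2OC)C(Oc2cc(OC)c(Oc3cc(OC)c(Oc4cc(OC)c(OC)c(OC)c4)c(OC)c3)c(OC)c2)C1=O | intermediate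
22 | 4-(DEF-O)-5-(AB-O)benzene-1,2,3-triol (dodecamethyl ether of the target) | Oc1cc(Oc2c(OC)cc(Oc3c(OC)cc(OC)cc3OC)cc2OC)c(Oc2cc(OC)c(Oc3cc(OC)c(Oc4cc(OC)c(OC)c(OC)c4)c(OC)c3)c(OC)c2)c(O)c1O | intermediate
23 | CNP0270681.0 (achiral hexameric phlorotannin with fifteen free OH groups) | Oc1cc(O)c(Oc2cc(O)c(Oc3cc(O)c(O)c(O)c3Oc3cc(O)c(Oc4cc(O)c(Oc5cc(O)c(O)c(O)c5)c(O)c4)c(O)c3)c(O)c2)c(O)c1 | target

**Totals**
Total step count: 11. Longest linear sequence: 9 steps (steps 1, 2, 3, 4, 5, 6, 9, 10, 11); steps 7 and 8 form the two-step side branch.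

**Three steps most likely to fail**

Step 10 (ring C annulation). Risks: the Breslow intermediate of 18 may protonate at the β-carbon and eject the AB phenoxide instead of attacking 19, or the tertiary alkoxide of 20 may attack C1 and close a furanone with loss of the AB phenol. Fallback, setting out from 18 and coming back at 22: replace the catalytic acyl anion by a stoichiometric, sulfur-masked one that leaves no free hydroxyl at C4. The lithium enolate of ethyl 1,3-dithiane-2-carboxylate (LiN(iPr)2, THF, −78 °C) adds 1,2 to the aldehyde of 18 to give ethyl 2-[(E)-1-hydroxy-3-(AB-O)-4-(DEF-O)but-2-en-1-yl]-1,3-dithiane-2-carboxylate F1. MnO2 in CH2Cl2 oxidises the allylic alcohol to ethyl 2-[(E)-3-(AB-O)-4-(DEF-O)but-2-enoyl]-1,3-dithiane-2-carboxylate F2. LiN(SiMe3)2 (2.2 equiv, THF, −78 to 0 °C) then effects the same γ-dienolate Dieckmann closure, now onto a substrate with no acidic or nucleophilic group at C4, giving 11-hydroxy-9-(AB-O)-10-(DEF-O)-1,5-dithiaspiro[5.5]undeca-8,10-dien-7-one F3. Alkylative hydrolysis of the dithioketal (MeI, aqueous MeCN, 50 °C, no base, reductive Na2S2O4 work-up) frees the C4 carbonyl, and the resulting trione tautomerises to 22.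

Step 9 (oxa-Michael addition to the ynal). Risks: ynal 12 may polymerise or isomerise to the allenal, and the di-ortho-substituted phenol 17 may add too slowly. Fallback, setting out from 10 and coming back at 18: make the vinyl ether bond at the ester oxidation level, where the acceptor is stable and can be heated. Alkyne 10 is deprotonated (n-BuLi, THF, −78 °C) and trapped with methyl chloroformate to give methyl 4-(DEF-O)but-2-ynoate F4. Phenol 17 is added with 1,4-diazabicyclo[2.2.2]octane (20 mol %) in MeCN at 50 °C to give methyl (E)-3-(AB-O)-4-(DEF-O)but-2-enoate F5. Reduction with iBu2AlH (CH2Cl2, −78 °C, Rochelle-salt work-up) gives (E)-3-(AB-O)-4-(DEF-O)but-2-en-1-ol F6, and MnO2 in CH2Cl2 oxidises this allylic alcohol to 18.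

Step 11 (global demethylation). Risks: twelve cleavages may stop short, and the free pentadeca-phenol is air-sensitive and hard to purify. Fallback, setting out from 22 and coming back at 23: isolate through a stable derivative. After the BBr3 treatment and aqueous quench, the crude phenol is not purified but acetylated at once (Ac2O, pyridine, rt) to the pentadecaacetate of the target F7. F7 is chromatographed on silica, and any partly methylated acetates are separated and resubmitted. Acid methanolysis (HCl generated from AcCl in degassed MeOH, rt, Ar) then removes the acetates and gives 23 on evaporation.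

**Further compounds**
F1 | step 10 | ethyl 2-[(E)-1-hydroxy-3-(AB-O)-4-(DEF-O)but-2-en-1-yl]-1,3-dithiane-2-carboxylate | CCOC(=O)C9(SCCCS9)C(O)/C=C(/Oc1c(OC)cc(Oc2c(OC)cc(OC)cc2OC)cc1OC)COc1cc(OC)c(Oc2cc(OC)c(Oc3cc(OC)c(OC)c(OC)c3)c(OC)c2)c(OC)c1
F2 | step 10 | ethyl 2-[(E)-3-(AB-O)-4-(DEF-O)but-2-enoyl]-1,3-dithiane-2-carboxylate | CCOC(=O)C9(SCCCS9)C(=O)/C=C(/Oc1c(OC)cc(Oc2c(OC)cc(OC)cc2OC)cc1OC)COc1cc(OC)c(Oc2cc(OC)c(Oc3cc(OC)c(OC)c(OC)c3)c(OC)c2)c(OC)c1
F3 | step 10 | 11-hydroxy-9-(AB-O)-10-(DEF-O)-1,5-dithiaspiro[5.5]undeca-8,10-dien-7-one | O=C9C=C(Oc1c(OC)cc(Oc2c(OC)cc(OC)cc2OC)cc1OC)C(Oc1cc(OC)c(Oc2cc(OC)c(Oc3cc(OC)c(OC)c(OC)c3)c(OC)c2)c(OC)c1)=C(O)C98SCCCS8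
F4 | step 9 | methyl 4-(DEF-O)but-2-ynoate | COC(=O)C#CCOc1cc(OC)c(Oc2cc(OC)c(Oc3cc(OC)c(OC)c(OC)c3)c(OC)c2)c(OC)c1
F5 | step 9 | methyl (E)-3-(AB-O)-4-(DEF-O)but-2-enoate | COC(=O)/C=C(/Oc1c(OC)cc(Oc2c(OC)cc(OC)cc2OC)cc1OC)COc1cc(OC)c(Oc2cc(OC)c(Oc3cc(OC)c(OC)c(OC)c3)c(OC)c2)c(OC)c1
F6 | step 9 | (E)-3-(AB-O)-4-(DEF-O)but-2-en-1-ol | OC/C=C(/Oc1c(OC)cc(Oc2c(OC)cc(OC)cc2OC)cc1OC)COc1cc(OC)c(Oc2cc(OC)c(Oc3cc(OC)c(OC)c(OC)c3)c(OC)c2)c(OC)c1
F7 | step 11 | pentadecaacetate of the target | CC(=O)Oc1cc(OC(C)=O)c(Oc2cc(OC(C)=O)c(Oc3cc(OC(C)=O)c(OC(C)=O)c(OC(C)=O)c3Oc3cc(OC(C)=O)c(Oc4cc(OC(C)=O)c(Oc5cc(OC(C)=O)c(OC(C)=O)c(OC(C)=O)c5)c(OC(C)=O)c4)c(OC(C)=O)c3)c(OC(C)=O)c2)c(OC(C)=O)c1
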